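**Retrosynthetic overview**
- The target is opened at its two aryl–O–alkyl ether bonds (C–O), which gives three simple aromatic building blocks: a vanillin unit (ring A), a 3,4,5-trioxygenated aryl unit (ring B) and methyl dihydroferulate (ring C).
- The ring C phenol is added to a ring B aryl ynoate (oxa-Michael, O1–C2 bond). Pd(OAc)2-mediated C–H closure then gives the aromatic benzofuran, which is the first and only ring formed.
- Selective removal of the central methyl ether of ring B frees the phenol. This is O-alkylated with a chloroacetyl oxazolidinone (C8–O bond), and an Evans syn-aldol with vanillin acetate builds the glycerol arm.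
- The furan ring is reduced last to the 2,3-cis dihydrofuran by a new asymmetric hydrogenation with a chiral bis(NHC)ruthenium catalyst. A Mitsunobu C–O inversion then corrects C7 from threo to erythro.
- A single LiBH4 reduction removes the auxiliary and all acyl groups and turns three carbonyl groups into the three CH2OH groups.

Assumption: the SMILES is read as the erythro (7R,8S) arylglycerol ether and the 2,3-cis (2R,3R) dihydrobenzofuran (both ring hydrogens on the same face); the route is built for exactly this isomer.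
In step 7 the ligand enantiomer that furnishes the (2R) sense is the one used. SINpEt = C2-symmetric 1,3-bis[1-(naphthalen-1-yl)ethyl]imidazolidin-2-ylidene.

**Route**

Step 1
Reactants: 1 5-iodo-1,2,3-trimethoxybenzene; 2 ethyl prop-2-ynoate (ethyl propiolate)
Product: 3 ethyl 3-(3,4,5-trimethoxyphenyl)prop-2-ynoate
Conditions: Pd(PPh3)2Cl2 (2 mol%), CuI (4 mol%), K2CO3 (2 equiv), THF, 65 °C, slow addition of 2 (3 equiv)
Reagents that add atoms: none
Why: Sonogashira coupling of an aryl iodide with a propiolate ester; the carbonate base (no amine) avoids conjugate addition to the ynoate.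

Step 2
Reactants: 3 ethyl 3-(3,4,5-trimethoxyphenyl)prop-2-ynoate; 4 methyl 3-(4-hydroxy-3-methoxyphenyl)propanoate (methyl dihydroferulate)
Product: 5 ethyl (Z)-3-[2-methoxy-4-(3-methoxy-3-oxopropyl)phenoxy]-3-(3,4,5-trimethoxyphenyl)prop-2-enoate (Z/E mixture, Z drawn)
Conditions: Cs2CO3 (20 mol%), DMF, 70 °C
Reagents that add atoms: none
Why: Oxa-Michael addition of the phenoxide to the β-carbon of the ynoate forms the O1–C2 aryl vinyl ether bond regiospecifically; both alkene isomers converge in step 3.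

Step 3
Reactants: 5 ethyl (Z)-3-[2-methoxy-4-(3-methoxy-3-oxopropyl)phenoxy]-3-(3,4,5-trimethoxyphenyl)prop-2-enoate
Product: 6 ethyl 7-methoxy-5-(3-methoxy-3-oxopropyl)-2-(3,4,5-trimethoxyphenyl)-1-benzofuran-3-carboxylate
Conditions: Pd(OAc)2 (10 mol%), PPh3 (10 mol%), AgO2CCF3 (2.2 equiv), PhCl, 110 °C
Reagents that add atoms: none
Why: Dehydrogenative (oxidative Heck-type) intramolecular C–H/C–H coupling: divalent palladium palladates the nucleophilic α-carbon of the β-aryloxyacrylate, activates the only free ortho C–H of ring C and closes C3–C3a, and AgO2CCF3 reoxidises zerovalent palladium.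

Step 4
Reactants: 6 ethyl 7-methoxy-5-(3-methoxy-3-oxopropyl)-2-(3,4,5-trimethoxyphenyl)-1-benzofuran-3-carboxylate
Product: 7 ethyl 2-(4-hydroxy-3,5-dimethoxyphenyl)-7-methoxy-5-(3-methoxy-3-oxopropyl)-1-benzofuran-3-carboxylate
Conditions: AlCl3 (5 equiv), CH2Cl2, 0 °C → rt; 1 M HCl work-up
Reagents that add atoms: none
Why: Lewis-acid aryl methyl ether cleavage is selective for the central methoxy group of a 1,2,3-trimethoxyarene, which is twisted out of plane, chelates AlCl3 with its neighbours and sits para to the vinylogous ester (classical pyrogallol trimethyl ether to syringyl demethylation).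

Step 5
Reactants: 7 ethyl 2-(4-hydroxy-3,5-dimethoxyphenyl)-7-methoxy-5-(3-methoxy-3-oxopropyl)-1-benzofuran-3-carboxylate; 8 (4R)-4-benzyl-3-(chloroacetyl)-1,3-oxazolidin-2-one
Product: 9 ethyl 2-[4-(2-[(4R)-4-benzyl-2-oxo-1,3-oxazolidin-3-yl]-2-oxoethoxy)-3,5-dimethoxyphenyl]-7-methoxy-5-(3-methoxy-3-oxopropyl)-1-benzofuran-3-carboxylate
Conditions: K2CO3 (1.5 equiv), MeCN, 50 °C
Reagents that add atoms: none
Why: Williamson ether synthesis (SN2 of the hindered phenoxide on the very reactive α-chloro imide) forms the C8–O aryl ether bond on the base-stable benzofuran.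

Step 6
Reactants: 9 ethyl 2-[4-(2-[(4R)-4-benzyl-2-oxo-1,3-oxazolidin-3-yl]-2-oxoethoxy)-3,5-dimethoxyphenyl]-7-methoxy-5-(3-methoxy-3-oxopropyl)-1-benzofuran-3-carboxylate; 10 4-formyl-2-methoxyphenyl acetate (vanillin acetate)
Product: 12 ethyl 2-[4-({(1S,2R)-1-[4-(acetyloxy)-3-methoxyphenyl]-3-[(4R)-4-benzyl-2-oxo-1,3-oxazolidin-3-yl]-1-hydroxy-3-oxopropan-2-yl}oxy)-3,5-dimethoxyphenyl]-7-methoxy-5-(3-methoxy-3-oxopropyl)-1-benzofuran-3-carboxylate, via dibutylboron Z-enolate 11 (not isolated)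
Conditions: Bu2BOTf (1.15 equiv), i-Pr2NEt (1.3 equiv), CH2Cl2, −78 → 0 °C; then 10, −78 → 0 °C; pH 7 buffer, MeOH, H2O2, 0 °C
Reagents that add atoms: dibutylboron triflate, CCCCB(CCCC)OS(=O)(=O)C(F)(F)F (its Bu2B group is present only in 11)
Why: Evans boron syn-aldol through the Z-enolate and a Zimmerman–Traxler chair: the (4R)-benzyl auxiliary sets C8 (8S in target numbering) and gives the syn (threo) adduct with C7 = S, which is corrected in step 8; the imide is enolised selectively over the two alkyl esters.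

Step 7
Reactants: 12 ethyl 2-[4-({(1S,2R)-1-[4-(acetyloxy)-3-methoxyphenyl]-3-[(4R)-4-benzyl-2-oxo-1,3-oxazolidin-3-yl]-1-hydroxy-3-oxopropan-2-yl}oxy)-3,5-dimethoxyphenyl]-7-methoxy-5-(3-methoxy-3-oxopropyl)-1-benzofuran-3-carboxylate
Product: 13 ethyl (2R,3S)-2-[4-({(1S,2R)-1-[4-(acetyloxy)-3-methoxyphenyl]-3-[(4R)-4-benzyl-2-oxo-1,3-oxazolidin-3-yl]-1-hydroxy-3-oxopropan-2-yl}oxy)-3,5-dimethoxyphenyl]-7-methoxy-5-(3-methoxy-3-oxopropyl)-2,3-dihydro-1-benzofuran-3-carboxylate (2,3-cis)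
Conditions: [Ru(cod)(2-methylallyl)2] (5 mol%), SINpEt·HBF4 (10 mol%, the enantiomer that leads to the 2R,3S ester), KOtBu (9 mol%), n-hexane, 70 °C (catalyst preformation); then H2 (100 bar), PhMe, 40 °C
Reagents that add atoms: none
Why: Proposed new method: enantio- and cis-selective hydrogenation of the tetrasubstituted C2=C3 bond of a 2-aryl-1-benzofuran-3-carboxylate by a chiral bis(NHC) complex of divalent ruthenium; the furan ring of a benzofuran keeps little aromatic stabilisation and is here a vinylogous carbonate (β-aryl-β-aryloxy acrylate), so face-selective coordination (steered by the naphthylethyl wings of the NHC) and syn delivery of both hydrogens should give only the 2,3-cis product, setting C2 = R and C3 = S (ester numbering, 3R in the target) together under base-free conditions that cannot epimerise the cis ester; closest known reaction type is the asymmetric hydrogenation of 2-substituted benzofurans and of flavones/chromones with the same catalyst family, not yet shown for 2,3-disubstituted benzofuran-3-carboxylates.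

Step 8
Reactants: 13 ethyl (2R,3S)-2-[4-({(1S,2R)-1-[4-(acetyloxy)-3-methoxyphenyl]-3-[(4R)-4-benzyl-2-oxo-1,3-oxazolidin-3-yl]-1-hydroxy-3-oxopropan-2-yl}oxy)-3,5-dimethoxyphenyl]-7-methoxy-5-(3-methoxy-3-oxopropyl)-2,3-dihydro-1-benzofuran-3-carboxylate
Product: 14 ethyl (2R,3S)-2-[4-({(1R,2R)-1-[4-(acetyloxy)-3-methoxyphenyl]-3-[(4R)-4-benzyl-2-oxo-1,3-oxazolidin-3-yl]-1-[(4-nitrobenzoyl)oxy]-3-oxopropan-2-yl}oxy)-3,5-dimethoxyphenyl]-7-methoxy-5-(3-methoxy-3-oxopropyl)-2,3-dihydro-1-benzofuran-3-carboxylate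
Conditions: 4-nitrobenzoic acid, PPh3, DIAD, THF, 0 °C → rt
Reagents that add atoms: 4-nitrobenzoic acid, OC(=O)c1ccc(cc1)[N+](=O)[O-]
Why: Mitsunobu esterification forms the C7–O bond with SN2 inversion (7S → 7R), turning the threo adduct into the erythro series; the 4-acetoxy group tempers benzylic ionisation and the neutral medium leaves the cis ester and C8 untouched.

Step 9
Reactants: 14 ethyl (2R,3S)-2-[4-({(1R,2R)-1-[4-(acetyloxy)-3-methoxyphenyl]-3-[(4R)-4-benzyl-2-oxo-1,3-oxazolidin-3-yl]-1-[(4-nitrobenzoyl)oxy]-3-oxopropan-2-yl}oxy)-3,5-dimethoxyphenyl]-7-methoxy-5-(3-methoxy-3-oxopropyl)-2,3-dihydro-1-benzofuran-3-carboxylate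
Product: 15 (1R,2S)-1-(4-hydroxy-3-methoxyphenyl)-2-{4-[(2R,3R)-3-(hydroxymethyl)-5-(3-hydroxypropyl)-7-methoxy-2,3-dihydro-1-benzofuran-2-yl]-2,6-dimethoxyphenoxy}propane-1,3-diol (CNP0301567.1)
Conditions: LiBH4 (8 equiv), THF–MeOH (10:1), 0 °C → rt; aq. NH4Cl
Reagents that add atoms: none
Why: Hydride reduction with LiBH4 cleaves the N-acyl oxazolidinone reductively to the C9 alcohol, reduces both alkyl esters to CH2OH and removes the nitrobenzoate and the aryl acetate in one operation (the nitro group survives); no stereocentre is touched because the C3 ester is reduced faster than it can epimerise at 0 °C.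

**Compound list**
1 | 5-iodo-1,2,3-trimethoxybenzene | COc1cc(I)cc(OC)c1OC | starting material
2 | ethyl prop-2-ynoate | CCOC(=O)C#C | starting material
3 | ethyl 3-(3,4,5-trimethoxyphenyl)prop-2-ynoate | CCOC(=O)C#Cc1cc(OC)c(OC)c(OC)c1 | intermediate
4 | methyl 3-(4-hydroxy-3-methoxyphenyl)propanoate | COC(=O)CCc1ccc(O)c(OC)c1 | starting material
5 | ethyl (Z)-3-[2-methoxy-4-(3-methoxy-3-oxopropyl)phenoxy]-3-(3,4,5-trimethoxyphenyl)prop-2-enoate (Z/E mixture, Z drawn) | CCOC(=O)/C=C(\Oc1ccc(CCC(=O)OC)cc1OC)c1cc(OC)c(OC)c(OC)c1 | intermediate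
6 | ethyl 7-methoxy-5-(3-methoxy-3-oxopropyl)-2-(3,4,5-trimethoxyphenyl)-1-benzofuran-3-carboxylate | CCOC(=O)c1c(-c2cc(OC)c(OC)c(OC)c2)oc2c(OC)cc(CCC(=O)OC)cc12 | intermediate
7 | ethyl 2-(4-hydroxy-3,5-dimethoxyphenyl)-7-methoxy-5-(3-methoxy-3-oxopropyl)-1-benzofuran-3-carboxylate | CCOC(=O)c1c(-c2cc(OC)c(O)c(OC)c2)oc2c(OC)cc(CCC(=O)OC)cc12 | intermediate
8 | (4R)-4-benzyl-3-(chloroacetyl)-1,3-oxazolidin-2-one | ClCC(=O)N1[C@H](Cc2ccccc2)COC1=O | starting material
9 | ethyl 2-[4-(2-[(4R)-4-benzyl-2-oxo-1,3-oxazolidin-3-yl]-2-oxoethoxy)-3,5-dimethoxyphenyl]-7-methoxy-5-(3-methoxy-3-oxopropyl)-1-benzofuran-3-carboxylate | CCOC(=O)c1c(-c2cc(OC)c(OCC(=O)N3[C@H](Cc4ccccc4)COC3=O)c(OC)c2)oc2c(OC)cc(CCC(=O)OC)cc12 | intermediate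
10 | 4-formyl-2-methoxyphenyl acetate | CC(=O)Oc1ccc(C=O)cc1OC | starting material
11 | ethyl 2-[4-({(Z)-2-[(4R)-4-benzyl-2-oxo-1,3-oxazolidin-3-yl]-2-[(dibutylboranyl)oxy]ethenyl}oxy)-3,5-dimethoxyphenyl]-7-methoxy-5-(3-methoxy-3-oxopropyl)-1-benzofuran-3-carboxylate (Z-boron enolate of 9) | CCCCB(CCCC)O/C(N1[C@H](Cc2ccccc2)COC1=O)=C\Oc1c(OC)cc(cc1OC)-c1oc2c(OC)cc(CCC(=O)OC)cc2c1C(=O)OCC | intermediate (not isolated)
12 | ethyl 2-[4-({(1S,2R)-1-[4-(acetyloxy)-3-methoxyphenyl]-3-[(4R)-4-benzyl-2-oxo-1,3-oxazolidin-3-yl]-1-hydroxy-3-oxopropan-2-yl}oxy)-3,5-dimethoxyphenyl]-7-methoxy-5-(3-methoxy-3-oxopropyl)-1-benzofuran-3-carboxylate | CCOC(=O)c1c(-c2cc(OC)c(O[C@H]([C@@H](O)c5ccc(OC(C)=O)c(OC)c5)C(=O)N3[C@H](Cc4ccccc4)COC3=O)c(OC)c2)oc2c(OC)cc(CCC(=O)OC)cc12 | intermediate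
13 | ethyl (2R,3S)-2-[4-({(1S,2R)-1-[4-(acetyloxy)-3-methoxyphenyl]-3-[(4R)-4-benzyl-2-oxo-1,3-oxazolidin-3-yl]-1-hydroxy-3-oxopropan-2-yl}oxy)-3,5-dimethoxyphenyl]-7-methoxy-5-(3-methoxy-3-oxopropyl)-2,3-dihydro-1-benzofuran-3-carboxylate (2,3-cis) | CCOC(=O)[C@@H]1[C@H](c2cc(OC)c(O[C@H]([C@@H](O)c5ccc(OC(C)=O)c(OC)c5)C(=O)N3[C@H](Cc4ccccc4)COC3=O)c(OC)c2)Oc2c(OC)cc(CCC(=O)OC)cc12 | intermediate
14 | ethyl (2R,3S)-2-[4-({(1R,2R)-1-[4-(acetyloxy)-3-methoxyphenyl]-3-[(4R)-4-benzyl-2-oxo-1,3-oxazolidin-3-yl]-1-[(4-nitrobenzoyl)oxy]-3-oxopropan-2-yl}oxy)-3,5-dimethoxyphenyl]-7-methoxy-5-(3-methoxy-3-oxopropyl)-2,3-dihydro-1-benzofuran-3-carboxylate | CCOC(=O)[C@@H]1[C@H](c2cc(OC)c(O[C@H]([C@H](OC(=O)c6ccc(cc6)[N+](=O)[O-])c5ccc(OC(C)=O)c(OC)c5)C(=O)N3[C@H](Cc4ccccc4)COC3=O)c(OC)c2)Oc2c(OC)cc(CCC(=O)OC)cc12 | intermediate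
15 | (1R,2S)-1-(4-hydroxy-3-methoxyphenyl)-2-{4-[(2R,3R)-3-(hydroxymethyl)-5-(3-hydroxypropyl)-7-methoxy-2,3-dihydro-1-benzofuran-2-yl]-2,6-dimethoxyphenoxy}propane-1,3-diol | COc1cc([C@@H](O)[C@H](CO)Oc2c(OC)cc([C@@H]3Oc4c(OC)cc(CCCO)cc4[C@@H]3CO)cc2OC)ccc1O | target

**Step count and risks**
Total step count: 9. Longest linear sequence: 9 steps (1 to 15; 2, 4, 8 and 10 enter as bought building blocks).

Three steps most likely to fail:

Step 7 (the proposed new hydrogenation): the tetrasubstituted, ester-bearing furan C=C may be inert to the catalyst or give low selectivity. The fallback uses known chemistry and moves stereocontrol from the catalyst to separation of diastereomers. It sets out from 12, which is hydrogenated over an achiral heterogeneous catalyst (5% Rh/Al2O3, H2 40 bar, EtOAc, 25 °C, stopped after one equivalent of H2), a known cis-selective reduction of the furan ring of benzofurans. This gives 13 together with the other cis isomer, ethyl (2S,3R)-2-[4-({(1S,2R)-1-[4-(acetyloxy)-3-methoxyphenyl]-3-[(4R)-4-benzyl-2-oxo-1,3-oxazolidin-3-yl]-1-hydroxy-3-oxopropan-2-yl}oxy)-3,5-dimethoxyphenyl]-7-methoxy-5-(3-methoxy-3-oxopropyl)-2,3-dihydro-1-benzofuran-3-carboxylate F3. The two are diastereomers because of the auxiliary and the side-chain stereocentres, so they are separated by preparative HPLC, and the route comes back at 13.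

Step 3 (oxidative C–H cyclisation): the β,β-disubstituted aryl vinyl ether may cyclise sluggishly or homocouple. The fallback replaces C–H activation by a halide-based intramolecular Heck closure. It sets out from 4, which is iodinated ortho to the hydroxyl (NIS, TsOH cat., MeCN) to methyl 3-(4-hydroxy-3-iodo-5-methoxyphenyl)propanoate F1. Oxa-Michael addition of F1 to 3 (Cs2CO3, DMF, 70 °C) gives ethyl (Z)-3-[2-iodo-6-methoxy-4-(3-methoxy-3-oxopropyl)phenoxy]-3-(3,4,5-trimethoxyphenyl)prop-2-enoate F2. Treatment of F2 with Pd(OAc)2, PPh3 and Ag2CO3 in MeCN at 80 °C closes the C3–C3a bond, and the route comes back at 6.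

Step 8 (Mitsunobu inversion at the benzylic, β-acyl carbinol): elimination to the enol ether or partial retention is possible. The fallback builds the erythro relationship directly in the aldol step, so no inversion is needed. It sets out from 7, which is alkylated with the commercial (4S) enantiomer of 8 (K2CO3, MeCN) to ethyl 2-[4-(2-[(4S)-4-benzyl-2-oxo-1,3-oxazolidin-3-yl]-2-oxoethoxy)-3,5-dimethoxyphenyl]-7-methoxy-5-(3-methoxy-3-oxopropyl)-1-benzofuran-3-carboxylate F4. Its dibutylboron enolate (Bu2BOTf, i-Pr2NEt) is added to 10 that has been precomplexed with Et2AlCl. This is the open-transition-state anti variant of the Evans aldol; it attacks the enolate face opposite to that of the chair reaction and therefore pairs the (4S) auxiliary with the required C8 configuration. The product is ethyl 2-[4-({(1R,2R)-1-[4-(acetyloxy)-3-methoxyphenyl]-3-[(4S)-4-benzyl-2-oxo-1,3-oxazolidin-3-yl]-1-hydroxy-3-oxopropan-2-yl}oxy)-3,5-dimethoxyphenyl]-7-methoxy-5-(3-methoxy-3-oxopropyl)-1-benzofuran-3-carboxylate F5. Hydrogenation under the conditions of step 7 gives ethyl (2R,3S)-2-[4-({(1R,2R)-1-[4-(acetyloxy)-3-methoxyphenyl]-3-[(4S)-4-benzyl-2-oxo-1,3-oxazolidin-3-yl]-1-hydroxy-3-oxopropan-2-yl}oxy)-3,5-dimethoxyphenyl]-7-methoxy-5-(3-methoxy-3-oxopropyl)-2,3-dihydro-1-benzofuran-3-carboxylate F6. LiBH4 reduction of F6 under the conditions of step 9 brings the route back at 15.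

Further compounds
F1 | step 3 | methyl 3-(4-hydroxy-3-iodo-5-methoxyphenyl)propanoate | COC(=O)CCc1cc(I)c(O)c(OC)c1
F2 | step 3 | ethyl (Z)-3-[2-iodo-6-methoxy-4-(3-methoxy-3-oxopropyl)phenoxy]-3-(3,4,5-trimethoxyphenyl)prop-2-enoate | CCOC(=O)/C=C(\Oc1c(I)cc(CCC(=O)OC)cc1OC)c1cc(OC)c(OC)c(OC)c1
F3 | step 7 | ethyl (2S,3R)-2-[4-({(1S,2R)-1-[4-(acetyloxy)-3-methoxyphenyl]-3-[(4R)-4-benzyl-2-oxo-1,3-oxazolidin-3-yl]-1-hydroxy-3-oxopropan-2-yl}oxy)-3,5-dimethoxyphenyl]-7-methoxy-5-(3-methoxy-3-oxopropyl)-2,3-dihydro-1-benzofuran-3-carboxylate | CCOC(=O)[C@H]1[C@@H](c2cc(OC)c(O[C@H]([C@@H](O)c5ccc(OC(C)=O)c(OC)c5)C(=O)N3[C@H](Cc4ccccc4)COC3=O)c(OC)c2)Oc2c(OC)cc(CCC(=O)OC)cc12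
F4 | step 8 | ethyl 2-[4-(2-[(4S)-4-benzyl-2-oxo-1,3-oxazolidin-3-yl]-2-oxoethoxy)-3,5-dimethoxyphenyl]-7-methoxy-5-(3-methoxy-3-oxopropyl)-1-benzofuran-3-carboxylate | CCOC(=O)c1c(-c2cc(OC)c(OCC(=O)N3[C@@H](Cc4ccccc4)COC3=O)c(OC)c2)oc2c(OC)cc(CCC(=O)OC)cc12
F5 | step 8 | ethyl 2-[4-({(1R,2R)-1-[4-(acetyloxy)-3-methoxyphenyl]-3-[(4S)-4-benzyl-2-oxo-1,3-oxazolidin-3-yl]-1-hydroxy-3-oxopropan-2-yl}oxy)-3,5-dimethoxyphenyl]-7-methoxy-5-(3-methoxy-3-oxopropyl)-1-benzofuran-3-carboxylate | CCOC(=O)c1c(-c2cc(OC)c(O[C@H]([C@H](O)c5ccc(OC(C)=O)c(OC)c5)C(=O)N3[C@@H](Cc4ccccc4)COC3=O)c(OC)c2)oc2c(OC)cc(CCC(=O)OC)cc12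
F6 | step 8 | ethyl (2R,3S)-2-[4-({(1R,2R)-1-[4-(acetyloxy)-3-methoxyphenyl]-3-[(4S)-4-benzyl-2-oxo-1,3-oxazolidin-3-yl]-1-hydroxy-3-oxopropan-2-yl}oxy)-3,5-dimethoxyphenyl]-7-methoxy-5-(3-methoxy-3-oxopropyl)-2,3-dihydro-1-benzofuran-3-carboxylate | CCOC(=O)[C@@H]1[C@H](c2cc(OC)c(O[C@H]([C@H](O)c5ccc(OC(C)=O)c(OC)c5)C(=O)N3[C@@H](Cc4ccccc4)COC3=O)c(OC)c2)Oc2c(OC)cc(CCC(=O)OC)cc12
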